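Remark: target 11 is achiral and is written in the diketo form, although it should exist largely as the chelated enol. Compounds 1, 2 and 4 are taken as commercial.

## The problem

1. Glyinflanin D (11) is a dibenzoylmethane. A C(=O)–CH2–C(=O) chain joins C6 of a 7-hydroxy-2,2-dimethyl-2H-chromene (benzene ring B, pyran ring D, atoms O1 to C8a) to C6' of a 2,2-dimethyl-2H-chromene (benzene ring A, pyran ring C, atoms O1' to C8a').
2. There is no stereocentre; the two ring alkenes are cis by ring constraint, so no stereocontrol is needed.
3. The hard point is site selectivity on ring B. Ring D is fused so that the C4a–C4 bond is para to the C7 hydroxyl. A free 2,4-dioxygenated aryl ketone, chelated between that hydroxyl and the C6 carbonyl, instead directs Claisen-type bond formation to the carbon between the two oxygens (future C8).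
4. Two chromene alkenes (C3=C4, C3'=C4') are sensitive to acid, oxidants and light, so they are best made late and together.
5. The ortho-hydroxy β-diketone cyclodehydrates under acid or heat and cleaves by retro-Claisen in hot alkali. It should appear last, under mild base with a buffered work-up.
6. The enabling feature is twofold. O1 and O1' are each para to the chain carbons C6 and C6', so both pyran rings map onto para-acyl aryl 1,1-dimethylpropargyl ethers. O7 is ortho to the C6 carbonyl, so the diketone is the Baker–Venkataraman isomer of an aryl ester in which O7 carries the C6' aroyl group.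
7. In that ester O7 is acylated and cannot chelate the C6 acetyl carbonyl. The ester bond, absent from 11, therefore serves as a temporary tether: it joins the halves, removes the misdirecting chelate, and later delivers the acyl group to carbon.

## Retrosynthesis

**11 to 10.** The bond between the central CH2 and the carbonyl on C6' is cut, giving ester 10 (6-acetylchromen-7-yl chromene-6-carboxylate). The forward reaction is a Baker–Venkataraman O-to-C acyl shift. An intermolecular Claisen union of two separate halves is the neighbouring cut; the intramolecular version is preferred because the ester is needed earlier for another purpose. The forward step must enolise the methyl ketone without retro-Claisen cleavage and without cyclodehydration on work-up.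

**10 to 7 (key).** Both aryl–vinyl bonds C4a–C4 and C4a'–C4' are cut, and each C3=C4 alkene returns to a terminal alkyne held on the pyran oxygen. Bis(propargyl ether) ester 7 has no pyran ring. Forward, each terminus passes through allenylphenol 8 and ortho-quinone methide 9. The neighbouring cuts are worse:
- Cutting O1–C2 (oxidative closure of C-prenyl phenols) needs an oxidant and C-prenyl groups placed against the same regiochemical bias.
- Cutting at C3=C4 (late dehydrogenation or dehydration) adds steps.

The forward cascade must run twice, and on ring B it must go to the carbon para to the aroyloxy group.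

**7 to 3 and 6.** The ester C–O bond is cut. This is a convergent esterification of the chelated phenol 3 with acid 6, and both halves are simple para-oxygenated aryl carbonyl compounds.

**3 to 1 and 2; 6 to 5 to 4 and 2.** The O–CMe2 ether bonds are cut. The same C5 chloride 2 alkylates the more acidic para-hydroxyl of 1 and of 4. The chelate of 1 is used here rather than fought: it keeps the ortho-hydroxyl free for the esterification. Saponification of 5 gives 6.

## Roads not taken

Alternative 1: This is the most obvious route. The same CH2–C(=O) bond is cut, but with both pyran rings already in place: 1-(7-hydroxy-2,2-dimethyl-2H-chromen-6-yl)ethan-1-one A1 is joined to 2,2-dimethyl-2H-chromene-6-carbonyl chloride A2 by Baker–Venkataraman or crossed Claisen. The weakness lies before the union. A1 must be built on a free, chelated dihydroxyacetophenone. There, cyclisation of ether 3 or condensation with 3-methylbut-2-enal goes to the carbon between the oxygens and gives the angular ketone 1-(5-hydroxy-2,2-dimethyl-2H-chromen-6-yl)ethan-1-one A3. Reaching A1 then needs a blocking group or a chromanone detour, and the two annulations run in separate flasks. The chosen plan forms the same kind of ester before the rings, so one bond does three jobs and both rings close in one step.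

Alternative 2: Core first, without a tether. Both C4a–C4 bonds are cut in the diketone itself. The forward key step would be the double cascade on 1-{2-hydroxy-4-[(2-methylbut-3-yn-2-yl)oxy]phenyl}-3-{4-[(2-methylbut-3-yn-2-yl)oxy]phenyl}propane-1,3-dione A4, made from 3 and 5 by crossed Claisen, one step shorter. In A4 the ring-B hydroxyl is free and chelated to the enolised diketone. That steers closure to the carbon between the oxygens, towards 1-(5-hydroxy-2,2-dimethyl-2H-chromen-6-yl)-3-(2,2-dimethyl-2H-chromen-6-yl)propane-1,3-dione A5. The hot, free ortho-hydroxy diketone is also prone to cyclodehydration. The ester tether costs one step and removes both problems.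

Alternative 3: Biomimetic. The O1–C2 and O1'–C2' bonds are cut, giving 1-[2,4-dihydroxy-5-(3-methylbut-2-en-1-yl)phenyl]-3-[4-hydroxy-3-(3-methylbut-2-en-1-yl)phenyl]propane-1,3-dione A6. The forward key step is a double dehydrogenative cyclisation with DDQ (benzylic hydride abstraction, ortho-quinone methide, oxa-6π closure). It is worse on three counts:
- The ring-B prenyl group must be placed para to the chelated hydroxyl, while direct C-prenylation favours the carbon between the oxygens.
- Three phenols must be masked for diketone formation and then freed.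
- An oxidant meets an enolised diketone and electron-rich phenols.

The chosen cascade reaches the same kind of ortho-quinone methide by isomerisation alone.

Key step: step 5

## Route

Step 1
Reactants: 1 1-(2,4-dihydroxyphenyl)ethan-1-one; 2 3-chloro-3-methylbut-1-yne
Product: 3 1-{2-hydroxy-4-[(2-methylbut-3-yn-2-yl)oxy]phenyl}ethan-1-one
Conditions: K2CO3 (2 equiv), KI (0.1 equiv), CuI (0.05 equiv), acetone, reflux, argon
Reagents that add atoms: none
Why: Copper-assisted O-alkylation of the more acidic para-hydroxyl by the tertiary propargylic chloride; the ortho-hydroxyl is held in the hydrogen bond to the acetyl group and stays free for step 4.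

Step 2
Reactants: 4 methyl 4-hydroxybenzoate; 2 3-chloro-3-methylbut-1-yne
Product: 5 methyl 4-[(2-methylbut-3-yn-2-yl)oxy]benzoate
Conditions: K2CO3 (2 equiv), KI (0.1 equiv), CuI (0.05 equiv), DMF, 65 °C, argon
Reagents that add atoms: none
Why: The same propargylic etherification on a para-alkoxycarbonyl phenol, a routine substrate class for this alkylation.

Step 3
Reactants: 5 methyl 4-[(2-methylbut-3-yn-2-yl)oxy]benzoate
Product: 6 4-[(2-methylbut-3-yn-2-yl)oxy]benzoic acid
Conditions: LiOH·H2O (3 equiv), THF/MeOH/H2O, rt; then 1 M HCl to pH 3, 0 °C
Reagents that add atoms: lithium hydroxide, [Li+].[OH-]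
Why: Ester saponification; the tertiary propargyl aryl ether is stable to base and should survive a brief, cold acidification.

Step 4
Reactants: 3 1-{2-hydroxy-4-[(2-methylbut-3-yn-2-yl)oxy]phenyl}ethan-1-one; 6 4-[(2-methylbut-3-yn-2-yl)oxy]benzoic acid
Product: 7 2-acetyl-5-[(2-methylbut-3-yn-2-yl)oxy]phenyl 4-[(2-methylbut-3-yn-2-yl)oxy]benzoate
Conditions: DIC (1.2 equiv), DMAP (0.2 equiv), CH2Cl2, 0 °C to rt
Reagents that add atoms: none
Why: Steglich esterification; the acylpyridinium from DMAP acylates the hydrogen-bonded phenol under neutral conditions that spare both ethers and do not enolise the ketone. This ester bond is the temporary tether.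

Step 5
Reactants: 7 2-acetyl-5-[(2-methylbut-3-yn-2-yl)oxy]phenyl 4-[(2-methylbut-3-yn-2-yl)oxy]benzoate
Product: 10 6-acetyl-2,2-dimethyl-2H-chromen-7-yl 2,2-dimethyl-2H-chromene-6-carboxylate, via bis(allenylphenol) ester 8 (not isolated), via bis(ortho-quinone methide) ester 9 (not isolated)
Conditions: 1,2-dichlorobenzene (0.05 M), 180 °C, argon, dark
Reagents that add atoms: none
Why: Each aryl 1,1-dimethylpropargyl ether undergoes an aromatic propargyl Claisen [3,3] shift to an ortho carbon and enolises to the ortho-allenylphenol (8); a [1,5]-hydrogen shift from the phenol O–H to the central allene carbon then gives the Z-configured ortho-quinone methide (9), which closes to the 2H-pyran (the two termini react independently; 8 and 9 are written with both at the same stage). The closest known reaction type is the thermal cyclisation of para-acyl and para-alkoxycarbonyl aryl 1,1-dimethylpropargyl ethers to 2,2-dimethyl-2H-chromenes, here run twice in one molecule. Rings C and D each close by a thermally allowed disrotatory oxa-6π electrocyclisation that forms the O–C2 bond after the [3,3] shift has made the C4a–C4 bond, so the net change at each terminus is a 6-endo hydroarylation of the alkyne. No stereocentre is formed: C2 and C2' carry two methyl groups and the new alkenes are cis by ring constraint. The selectivity needed is migration on ring B to the carbon para to the aroyloxy group (future C4a) and not to the carbon between the two oxygens (future C8). The tether should secure this in two ways: the acylated O7 cannot form the hydrogen-bonded chelate with the acetyl carbonyl that directs the free phenol towards C8, and the C8 site is flanked by the aroyloxy group and the migrating ether while the C4a site has only hydrogen on its other side. Ring A has two equivalent ortho carbons, the geminal methyl groups speed the [3,3] step, and the ester and methyl ketone are inert to neutral heating.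

Step 6
Reactants: 10 6-acetyl-2,2-dimethyl-2H-chromen-7-yl 2,2-dimethyl-2H-chromene-6-carboxylate
Product: 11 1-(7-hydroxy-2,2-dimethyl-2H-chromen-6-yl)-3-(2,2-dimethyl-2H-chromen-6-yl)propane-1,3-dione (glyinflanin D)
Conditions: KOtBu (2.5 equiv), THF, 0 °C to rt; then AcOH, 0 °C
Reagents that add atoms: none
Why: Baker–Venkataraman rearrangement; the enolate of the methyl ketone attacks the neighbouring aryl ester carbonyl through a six-membered cyclic transition state and the tetrahedral intermediate expels the C7 phenoxide, which breaks the tether and forms the CH2–C(=O) bond. The product rests as its enolate–phenoxide until buffered acidification, which should avoid retro-Claisen cleavage and cyclodehydration; the chromene alkenes are inert to base.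

## Compound list

1 | 1-(2,4-dihydroxyphenyl)ethan-1-one | CC(=O)c1ccc(O)cc1O | starting material
2 | 3-chloro-3-methylbut-1-yne | C#CC(C)(C)Cl | starting material
3 | 1-{2-hydroxy-4-[(2-methylbut-3-yn-2-yl)oxy]phenyl}ethan-1-one | CC(=O)c1ccc(OC(C)(C)C#C)cc1O | intermediate
4 | methyl 4-hydroxybenzoate | COC(=O)c1ccc(O)cc1 | starting material
5 | methyl 4-[(2-methylbut-3-yn-2-yl)oxy]benzoate | COC(=O)c1ccc(OC(C)(C)C#C)cc1 | intermediate
6 | 4-[(2-methylbut-3-yn-2-yl)oxy]benzoic acid | OC(=O)c1ccc(OC(C)(C)C#C)cc1 | intermediate
7 | 2-acetyl-5-[(2-methylbut-3-yn-2-yl)oxy]phenyl 4-[(2-methylbut-3-yn-2-yl)oxy]benzoate | CC(=O)c1ccc(OC(C)(C)C#C)cc1OC(=O)c1ccc(OC(C)(C)C#C)cc1 | intermediate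
8 | 2-acetyl-5-hydroxy-4-(3-methylbuta-1,2-dien-1-yl)phenyl 4-hydroxy-3-(3-methylbuta-1,2-dien-1-yl)benzoate | CC(=O)c1cc(C=C=C(C)C)c(O)cc1OC(=O)c1ccc(O)c(C=C=C(C)C)c1 | intermediate (not isolated)
9 | 2-acetyl-4-(3-methylbut-2-en-1-ylidene)-5-oxocyclohexa-1(6),2-dien-1-yl 3-(3-methylbut-2-en-1-ylidene)-4-oxocyclohexa-1,5-diene-1-carboxylate | O=C1C=C(OC(=O)C2=C/C(=C/C=C(C)C)C(=O)C=C2)C(C(C)=O)=C/C1=C/C=C(C)C | intermediate (not isolated)
10 | 6-acetyl-2,2-dimethyl-2H-chromen-7-yl 2,2-dimethyl-2H-chromene-6-carboxylate | CC(=O)c1cc2C=CC(C)(C)Oc2cc1OC(=O)c1ccc2OC(C)(C)C=Cc2c1 | intermediate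
11 | glyinflanin D, 1-(7-hydroxy-2,2-dimethyl-2H-chromen-6-yl)-3-(2,2-dimethyl-2H-chromen-6-yl)propane-1,3-dione | CC1(C)C=Cc2cc(C(=O)CC(=O)c3cc4c(cc3O)OC(C)(C)C=C4)ccc2O1 | target

## Step count and risks

Total: 6 steps. Longest linear sequence: 5 steps (steps 2, 3, 4, 5, 6, from 4).

**Step 5 (key).** The main risk is insufficient site selectivity on ring B. The aroyloxy group is a weaker donor than an alkoxy group and an inductive acceptor, so part of the migration may go to the carbon between the two oxygens. Slow closure of the second terminus and thermal oligomerisation of the ortho-quinone methide stage are lesser risks. The fallback blocks the competing carbon with iodine.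
- It sets out from 1. Iodination between the two hydroxyls (I2, HIO3, aqueous EtOH) should give 1-(2,4-dihydroxy-3-iodophenyl)ethan-1-one F1.
- Etherification with 2 as in step 1 would give 1-{2-hydroxy-3-iodo-4-[(2-methylbut-3-yn-2-yl)oxy]phenyl}ethan-1-one F2.
- Esterification with 6 as in step 4 would give 2-acetyl-6-iodo-5-[(2-methylbut-3-yn-2-yl)oxy]phenyl 4-[(2-methylbut-3-yn-2-yl)oxy]benzoate F3.
- The thermal cascade, now with only one open ortho carbon on ring B, would give 6-acetyl-8-iodo-2,2-dimethyl-2H-chromen-7-yl 2,2-dimethyl-2H-chromene-6-carboxylate F4.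
- Hydrodeiodination (Pd(OAc)2, PPh3, HCO2Na, DMF, 80 °C) comes back to the route at 10.

**Step 6.** Intermolecular attack of the alkoxide on the aryl ester may compete with enolisation. The product may undergo retro-Claisen cleavage if left in base, or cyclodehydration if the work-up is too acidic. The fallback replaces the intramolecular acyl shift by an intermolecular condensation.
- It sets out from 10. Cleavage with NaOMe in MeOH (then AcOH) would give 1-(7-hydroxy-2,2-dimethyl-2H-chromen-6-yl)ethan-1-one F5 and methyl 2,2-dimethyl-2H-chromene-6-carboxylate F6.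
- Crossed Claisen condensation of the dianion of F5 with F6 (LiN(SiMe3)2, 3.2 equiv, THF, −78 °C to rt, then AcOH) comes back to the route at 11.

**Step 1.** The tertiary chloride may lose HCl to the enyne faster than it etherifies, and conversion of the phenol may stall. The fallback changes the electrophile and the mechanism to a copper-catalysed propargylic substitution of an ester leaving group.
- It sets out from 1. 2-Methylbut-3-yn-2-yl trifluoroacetate F7 is made in the flask from 2-methylbut-3-yn-2-ol and trifluoroacetic anhydride (DBU, MeCN, 0 °C).
- F7 is then treated with 1 and CuCl2 (0.01 equiv) at 0 °C, which comes back to the route at 3.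

## Further compounds

F1 | step 5 | 1-(2,4-dihydroxy-3-iodophenyl)ethan-1-one | CC(=O)c1ccc(O)c(I)c1O
F2 | step 5 | 1-{2-hydroxy-3-iodo-4-[(2-methylbut-3-yn-2-yl)oxy]phenyl}ethan-1-one | CC(=O)c1ccc(OC(C)(C)C#C)c(I)c1O
F3 | step 5 | 2-acetyl-6-iodo-5-[(2-methylbut-3-yn-2-yl)oxy]phenyl 4-[(2-methylbut-3-yn-2-yl)oxy]benzoate | CC(=O)c1ccc(OC(C)(C)C#C)c(I)c1OC(=O)c1ccc(OC(C)(C)C#C)cc1
F4 | step 5 | 6-acetyl-8-iodo-2,2-dimethyl-2H-chromen-7-yl 2,2-dimethyl-2H-chromene-6-carboxylate | CC(=O)c1cc2C=CC(C)(C)Oc2c(I)c1OC(=O)c1ccc2OC(C)(C)C=Cc2c1
F5 | step 6 | 1-(7-hydroxy-2,2-dimethyl-2H-chromen-6-yl)ethan-1-one | CC(=O)c1cc2C=CC(C)(C)Oc2cc1O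
F6 | step 6 | methyl 2,2-dimethyl-2H-chromene-6-carboxylate | COC(=O)c1ccc2OC(C)(C)C=Cc2c1
F7 | step 1 | 2-methylbut-3-yn-2-yl trifluoroacetate | C#CC(C)(C)OC(=O)C(F)(F)F
A1 | alternative 1 | 1-(7-hydroxy-2,2-dimethyl-2H-chromen-6-yl)ethan-1-one | CC(=O)c1cc2C=CC(C)(C)Oc2cc1O
A2 | alternative 1 | 2,2-dimethyl-2H-chromene-6-carbonyl chloride | ClC(=O)c1ccc2OC(C)(C)C=Cc2c1
A3 | alternative 1 | 1-(5-hydroxy-2,2-dimethyl-2H-chromen-6-yl)ethan-1-one | CC(=O)c1ccc2OC(C)(C)C=Cc2c1O
A4 | alternative 2 | 1-{2-hydroxy-4-[(2-methylbut-3-yn-2-yl)oxy]phenyl}-3-{4-[(2-methylbut-3-yn-2-yl)oxy]phenyl}propane-1,3-dione | C#CC(C)(C)Oc1ccc(cc1)C(=O)CC(=O)c1ccc(OC(C)(C)C#C)cc1O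
A5 | alternative 2 | 1-(5-hydroxy-2,2-dimethyl-2H-chromen-6-yl)-3-(2,2-dimethyl-2H-chromen-6-yl)propane-1,3-dione | CC1(C)C=Cc2cc(ccc2O1)C(=O)CC(=O)c1ccc2OC(C)(C)C=Cc2c1O
A6 | alternative 3 | 1-[2,4-dihydroxy-5-(3-methylbut-2-en-1-yl)phenyl]-3-[4-hydroxy-3-(3-methylbut-2-en-1-yl)phenyl]propane-1,3-dione | CC(C)=CCc1cc(ccc1O)C(=O)CC(=O)c1cc(CC=C(C)C)c(O)cc1O
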